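**Strategy**

The plan rests on inserting ethylene (C6–C7) between an acyl carbon, C8, and C5 to close ring B. It exploits two features: the exocyclic methylene at C8, which is a masked ketone, and the C4 carboxyl, which can activate a ring-A C4=C5 alkene so that C5 is a radical acceptor. In one operation an acyl radical made from a C8 aldehyde adds to ethylene (C7–C8) and the new radical closes 6-exo onto C5 (C5–C6), fixing the cis A/B fusion against the C10 quaternary methyl centre. The precursor is a monocyclic cyclohexenecarboxylate with an α-branched aldehyde side arm on C10.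

Key step: step 8

Remark on the chemistry: labdane numbering is used and β denotes the face of the C10 methyl. The target SMILES is read as (4S,5S,9R,10R,13S), a cis-fused decalin with H-5, H-9 and the C4 carboxyl on the β-face and the C9 side chain and C4 methyl on the α-face.

**Route**

Step 1
Reactants: 1 (S)-citronellol
Product: 2 (S)-tert-butyl[(3,7-dimethyloct-6-en-1-yl)oxy]diphenylsilane
Conditions: TBDPSCl, imidazole, DMF, rt
Reagents that add atoms: tert-butyl(chloro)diphenylsilane, CC(C)(C)[Si](Cl)(c1ccccc1)c1ccccc1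
Why: Silylation of the primary alcohol gives an ether that should survive hydride, organometallic, radical and basic steps; the C13 centre comes from the chiral pool.

Step 2
Reactants: 2 (S)-tert-butyl[(3,7-dimethyloct-6-en-1-yl)oxy]diphenylsilane
Product: 4 (4S)-6-[(tert-butyldiphenylsilyl)oxy]-4-methylhexanal, via ozonide 3 (not isolated)
Conditions: O3, CH2Cl2, −78 °C; then PPh3, → rt
Reagents that add atoms: ozone, [O-][O+]=O
Why: Ozonolysis with reductive work-up cleaves the trisubstituted alkene to the aldehyde whose carbonyl carbon becomes C9.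

Step 3
Reactants: 4 (4S)-6-[(tert-butyldiphenylsilyl)oxy]-4-methylhexanal
Product: 5 (5S)-7-[(tert-butyldiphenylsilyl)oxy]-5-methylhept-1-yne
Conditions: dimethyl (1-diazo-2-oxopropyl)phosphonate, K2CO3, MeOH, rt
Reagents that add atoms: dimethyl (1-diazo-2-oxopropyl)phosphonate, CC(=O)C(=[N+]=[N-])P(=O)(OC)OC
Why: Seyferth–Gilbert homologation under mild base converts the unbranched aldehyde into the terminal alkyne, adding the carbon that becomes C8.

Step 4
Reactants: 5 (5S)-7-[(tert-butyldiphenylsilyl)oxy]-5-methylhept-1-yne, 6 3-methylcyclohex-2-en-1-one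
Product: 10 (3S)-3-methyl-3-[(5S)-7-(tert-butyldiphenylsilyloxy)-5-methylhept-1-en-2-yl]cyclohex-1-en-1-yl trifluoromethanesulfonate, via alkenylaluminium 7 (not isolated), via aluminium enolate 8 (not isolated), via lithium aluminate enolate 9 (not isolated)
Conditions: 5, i-Bu2AlH, NiCl2(dppp) (3 mol %), THF, rt; then 6, Cu(OTf)2 (5 mol %), chiral sulfonate-bearing imidazolinium salt (NHC precursor), −30 °C; then MeLi, −78 °C; then N-(5-chloropyridin-2-yl)bis(trifluoromethanesulfonyl)imide, → 0 °C
Reagents that add atoms: N-(5-chloropyridin-2-yl)-1,1,1-trifluoro-N-(trifluoromethylsulfonyl)methanesulfonamide, O=S(=O)(N(c1ccc(Cl)cn1)S(=O)(=O)C(F)(F)F)C(F)(F)F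
Why: Nickel-catalysed α-selective hydroalumination gives the internal alkenylalane, copper-catalysed asymmetric conjugate addition sets the C10 quaternary centre under catalyst control (ligand antipode chosen to give 3S), and the regiodefined enolate, activated as its aluminate, is trapped as the C4=C5 enol triflate.

Step 5
Reactants: 10 enol triflate
Product: 11 2-(trimethylsilyl)ethyl (3S)-3-methyl-3-[(5S)-7-(tert-butyldiphenylsilyloxy)-5-methylhept-1-en-2-yl]cyclohex-1-ene-1-carboxylate
Conditions: Pd(OAc)2 (5 mol %), PPh3, CO (1 atm), Me3SiCH2CH2OH (excess), Et3N, DMF, 50 °C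
Reagents that add atoms: carbon monoxide, [C-]#[O+]; 2-(trimethylsilyl)ethanol, C[Si](C)(C)CCO
Why: Palladium-catalysed alkoxycarbonylation of the vinyl triflate installs C19 as a fluoride-cleavable ester and makes C5 the β-carbon of an enoate.

Step 6
Reactants: 11 enoate
Product: 13 2-(trimethylsilyl)ethyl (3S)-3-[(5S)-7-(tert-butyldiphenylsilyloxy)-1-hydroxy-5-methylheptan-2-yl]-3-methylcyclohex-1-ene-1-carboxylate (both C9 epimers), via alkylborane 12 (not isolated)
Conditions: 9-BBN, THF, 0 → 50 °C; then H2O2, NaOAc (aq), 0 °C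
Reagents that add atoms: hydrogen peroxide, OO
Why: Hydroboration–oxidation is anti-Markovnikov on the electron-rich 1,1-disubstituted alkene and should leave the conjugated ester alone; C9 forms without control, which is harmless because it is equilibrated in step 9.

Step 7
Reactants: 13 primary alcohol
Product: 14 2-(trimethylsilyl)ethyl (3S)-3-[(5S)-7-(tert-butyldiphenylsilyloxy)-5-methyl-1-oxoheptan-2-yl]-3-methylcyclohex-1-ene-1-carboxylate (both C9 epimers)
Conditions: DMP, NaHCO3, CH2Cl2, 0 °C → rt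
Reagents that add atoms: none
Why: Dess–Martin oxidation gives the C8 aldehyde under neutral conditions without touching the silyl ether or the enoate.

Step 8
Reactants: 14 aldehyde, 15 ethylene
Product: 16 2-(trimethylsilyl)ethyl (5β,13S)-15-(tert-butyldiphenylsilyloxy)-8-oxo-17,18-dinorlabdan-19-oate (cis-fused, H-5 cis to CH3-10; mixture at C4 and C9)
Conditions: (n-Bu4N)4[W10O32] (2 mol %), ethylene (20 bar), MeCN/PhCF3, 390 nm LED, 10 °C
Reagents that add atoms: none
Why: Proposed new method: excited decatungstate abstracts the formyl hydrogen of 14 to give a nucleophilic acyl radical at C8, which adds to ethylene (C7–C8); the primary radical at C6 then closes onto C5, the β-carbon of the ring-A enoate (C5–C6), and the tertiary α-ester radical at C4 is quenched by back hydrogen-atom transfer from the reduced polyoxometalate, so the step is redox-neutral and adds only C2H4. The closest known reaction types are decatungstate- or thiol-mediated radical hydroacylation of alkenes by aldehydes (Giese type) and tandem acyl-radical addition–cyclisation annulations; new is ethylene as the relay alkene in a [4+2] sense. Ring B closes in the 6-exo-trig mode. C5 is controlled by the C10 quaternary centre: with the tether pseudo-equatorial on C10 the radical attacks C5 axially, anti to the pseudo-axial C10 methyl, which can only give the cis-fused decalin; C4 and C9 arise as mixtures and are corrected in step 9. The step needs addition to ethylene to outrun decarbonylation and cyclisation to outrun further ethylene uptake, which ethylene pressure at low temperature, the polarity match of the C6 radical with the enoate and the gem-disubstituted tether should secure, while direct closure of the acyl radical is excluded because C5 and C4 are reachable only by 4-exo or 5-endo modes.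

Step 9
Reactants: 16 cis-fused keto ester (mixture at C4 and C9)
Product: 19 2-(trimethylsilyl)ethyl (5β,9β,13S)-15-(tert-butyldiphenylsilyloxy)-8-oxo-17-norlabdan-19-oate, via silyl enol ether 17 (not isolated), via C4-methylated silyl enol ether 18 (not isolated)
Conditions: LiN(i-Pr)2 (LDA, 1.05 equiv), THF, −78 °C, then TMSCl (1.05 equiv); LDA (1.5 equiv), −78 → −30 °C; MeI, DMPU, → 0 °C; then K2CO3, MeOH, rt
Reagents that add atoms: iodomethane, CI
Why: Kinetic enolisation masks the ketone as its C7 silyl enol ether, the hindered ester enolate is then methylated on the α-face because the axial C10 methyl screens the β-face of C4 in the chair that keeps C4 equatorial on ring B (ester enolate alkylation), and methanolysis returns the ketone and equilibrates C9 to the epimer with the side chain equatorial, which should be clearly favoured once C4 is quaternary.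

Step 10
Reactants: 19 keto ester
Product: 20 2-(trimethylsilyl)ethyl (5β,9β,13S)-15-(tert-butyldiphenylsilyloxy)labd-8(17)-en-19-oate
Conditions: Ph3PCH3Br, KOt-Bu, toluene, rt → 60 °C
Reagents that add atoms: methyltriphenylphosphonium bromide, C[P+](c1ccccc1)(c1ccccc1)c1ccccc1.[Br-]
Why: Wittig methylenation of the hindered C8 ketone installs C17; the base can only return C9 to its thermodynamic configuration and C4 has no α-hydrogen left.

Step 11
Reactants: 20 silyl ether
Product: 21 2-(trimethylsilyl)ethyl (5β,9β,13S)-15-hydroxylabd-8(17)-en-19-oate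
Conditions: HF·pyridine, pyridine, THF, 0 °C → rt
Reagents that add atoms: none
Why: Buffered HF cleaves the primary silyl ether while the β-silylethyl ester, which needs nucleophilic fluoride, and the exocyclic alkene should persist.

Step 12
Reactants: 22 caffeic acid
Product: 24 (E)-3-[3,4-bis(tert-butyldimethylsilyloxy)phenyl]acrylic acid, via tris-silylated caffeate 23 (not isolated)
Conditions: TBSCl, imidazole, DMF, rt; then AcOH, THF/H2O, rt
Reagents that add atoms: tert-butyl(chloro)dimethylsilane, CC(C)(C)[Si](C)(C)Cl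
Why: Exhaustive silylation followed by selective hydrolysis of the labile silyl ester protects the catechol and frees the acid.

Step 13
Reactants: 21 primary alcohol, 24 protected caffeic acid
Product: 25 2-(trimethylsilyl)ethyl (5β,9β,13S)-15-{(E)-3-[3,4-bis(tert-butyldimethylsilyloxy)phenyl]acryloyloxy}labd-8(17)-en-19-oate
Conditions: DCC, DMAP (cat.), CH2Cl2, 0 °C → rt
Reagents that add atoms: none
Why: Steglich esterification of the unhindered C15 alcohol with the cinnamic acid proceeds without touching the E-alkene or any stereocentre.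

Step 14
Reactants: 25 fully protected ester
Product: 26 CNP0130717.2, (5β,9β,13S)-15-[(E)-caffeoyloxy]labd-8(17)-en-19-oic acid (4S,5S,9R,10R,13S)
Conditions: n-Bu4NF, AcOH, THF, 0 °C → rt (degassed)
Reagents that add atoms: none
Why: Fluoride removes both aryl silyl ethers and fragments the β-silylethyl ester at silicon, so the hindered C19 acid is released without hydrolytic conditions that would cleave the caffeate.

**Compound list**

1 | (S)-citronellol, (3S)-3,7-dimethyloct-6-en-1-ol | CC(C)=CCC[C@H](C)CCO | starting material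
2 | (S)-tert-butyl[(3,7-dimethyloct-6-en-1-yl)oxy]diphenylsilane | CC(C)=CCC[C@H](C)CCO[Si](c1ccccc1)(c1ccccc1)C(C)(C)C | intermediate
3 | ozonide of 2 (3,3-dimethyl-1,2,4-trioxolane carrying the silyloxy chain at C5) | CC1(C)OOC(CC[C@H](C)CCO[Si](c2ccccc2)(c2ccccc2)C(C)(C)C)O1 | intermediate
4 | (4S)-6-[(tert-butyldiphenylsilyl)oxy]-4-methylhexanal | O=CCC[C@H](C)CCO[Si](c1ccccc1)(c1ccccc1)C(C)(C)C | intermediate
5 | (5S)-7-[(tert-butyldiphenylsilyl)oxy]-5-methylhept-1-yne | C#CCC[C@H](C)CCO[Si](c1ccccc1)(c1ccccc1)C(C)(C)C | intermediate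
6 | 3-methylcyclohex-2-en-1-one | CC1=CC(=O)CCC1 | starting material
7 | diisobutyl[(5S)-7-(tert-butyldiphenylsilyloxy)-5-methylhept-1-en-2-yl]aluminium | C=C(CC[C@H](C)CCO[Si](c1ccccc1)(c1ccccc1)C(C)(C)C)[Al](CC(C)C)CC(C)C | intermediate
8 | diisobutylaluminium enolate of (3S)-3-methyl-3-(alkenyl)cyclohexanone | CC(C)C[Al](CC(C)C)OC1=C[C@@](C)(C(=C)CC[C@H](C)CCO[Si](c2ccccc2)(c2ccccc2)C(C)(C)C)CCC1 | intermediate
9 | lithium methyl(diisobutyl)aluminate of enolate 8 | [Li+].CC(C)C[Al-](C)(CC(C)C)OC1=C[C@@](C)(C(=C)CC[C@H](C)CCO[Si](c2ccccc2)(c2ccccc2)C(C)(C)C)CCC1 | intermediate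
10 | (3S)-3-methyl-3-[(5S)-7-(tert-butyldiphenylsilyloxy)-5-methylhept-1-en-2-yl]cyclohex-1-en-1-yl trifluoromethanesulfonate | O=S(=O)(OC1=C[C@@](C)(C(=C)CC[C@H](C)CCO[Si](c2ccccc2)(c2ccccc2)C(C)(C)C)CCC1)C(F)(F)F | intermediate
11 | 2-(trimethylsilyl)ethyl (3S)-3-methyl-3-[(5S)-7-(tert-butyldiphenylsilyloxy)-5-methylhept-1-en-2-yl]cyclohex-1-ene-1-carboxylate | C[Si](C)(C)CCOC(=O)C1=C[C@@](C)(C(=C)CC[C@H](C)CCO[Si](c2ccccc2)(c2ccccc2)C(C)(C)C)CCC1 | intermediate
12 | B-alkyl-9-borabicyclo[3.3.1]nonane from 11 (boron on C8) | C[Si](C)(C)CCOC(=O)C1=C[C@@](C)(C(CB2C3CCCC2CCC3)CC[C@H](C)CCO[Si](c2ccccc2)(c2ccccc2)C(C)(C)C)CCC1 | intermediate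
13 | 2-(trimethylsilyl)ethyl (3S)-3-[(5S)-7-(tert-butyldiphenylsilyloxy)-1-hydroxy-5-methylheptan-2-yl]-3-methylcyclohex-1-ene-1-carboxylate (C9 epimers) | C[Si](C)(C)CCOC(=O)C1=C[C@@](C)(C(CO)CC[C@H](C)CCO[Si](c2ccccc2)(c2ccccc2)C(C)(C)C)CCC1 | intermediate
14 | 2-(trimethylsilyl)ethyl (3S)-3-[(5S)-7-(tert-butyldiphenylsilyloxy)-5-methyl-1-oxoheptan-2-yl]-3-methylcyclohex-1-ene-1-carboxylate (C9 epimers) | C[Si](C)(C)CCOC(=O)C1=C[C@@](C)(C(C=O)CC[C@H](C)CCO[Si](c2ccccc2)(c2ccccc2)C(C)(C)C)CCC1 | intermediate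
15 | ethylene | C=C | starting material
16 | 2-(trimethylsilyl)ethyl (5β,13S)-15-(tert-butyldiphenylsilyloxy)-8-oxo-17,18-dinorlabdan-19-oate (cis-fused; C4 and C9 epimers) | O=C1CC[C@H]2[C@](C)(CCCC2C(=O)OCC[Si](C)(C)C)C1CC[C@H](C)CCO[Si](c1ccccc1)(c1ccccc1)C(C)(C)C | intermediate
17 | C7-ene 8-trimethylsilyl enol ether of 16 | C[Si](C)(C)OC1=CC[C@H]2[C@](C)(CCCC2C(=O)OCC[Si](C)(C)C)C1CC[C@H](C)CCO[Si](c1ccccc1)(c1ccccc1)C(C)(C)C | intermediate
18 | C4-methylated silyl enol ether (4α-CH3, 4β-ester) | C[Si](C)(C)OC1=CC[C@H]2[C@](C)(CCC[C@]2(C)C(=O)OCC[Si](C)(C)C)C1CC[C@H](C)CCO[Si](c1ccccc1)(c1ccccc1)C(C)(C)C | intermediate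
19 | 2-(trimethylsilyl)ethyl (5β,9β,13S)-15-(tert-butyldiphenylsilyloxy)-8-oxo-17-norlabdan-19-oate | O=C1CC[C@H]2[C@](C)(CCC[C@]2(C)C(=O)OCC[Si](C)(C)C)[C@@H]1CC[C@H](C)CCO[Si](c1ccccc1)(c1ccccc1)C(C)(C)C | intermediate
20 | 2-(trimethylsilyl)ethyl (5β,9β,13S)-15-(tert-butyldiphenylsilyloxy)labd-8(17)-en-19-oate | C=C1CC[C@H]2[C@](C)(CCC[C@]2(C)C(=O)OCC[Si](C)(C)C)[C@@H]1CC[C@H](C)CCO[Si](c1ccccc1)(c1ccccc1)C(C)(C)C | intermediate
21 | 2-(trimethylsilyl)ethyl (5β,9β,13S)-15-hydroxylabd-8(17)-en-19-oate | C=C1CC[C@H]2[C@](C)(CCC[C@]2(C)C(=O)OCC[Si](C)(C)C)[C@@H]1CC[C@H](C)CCO | intermediate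
22 | caffeic acid, (E)-3-(3,4-dihydroxyphenyl)acrylic acid | O=C(O)/C=C/c1ccc(O)c(O)c1 | starting material
23 | tert-butyldimethylsilyl (E)-3-[3,4-bis(tert-butyldimethylsilyloxy)phenyl]acrylate | CC(C)(C)[Si](C)(C)OC(=O)/C=C/c1ccc(O[Si](C)(C)C(C)(C)C)c(O[Si](C)(C)C(C)(C)C)c1 | intermediate
24 | (E)-3-[3,4-bis(tert-butyldimethylsilyloxy)phenyl]acrylic acid | O=C(O)/C=C/c1ccc(O[Si](C)(C)C(C)(C)C)c(O[Si](C)(C)C(C)(C)C)c1 | intermediate
25 | 2-(trimethylsilyl)ethyl (5β,9β,13S)-15-{(E)-3-[3,4-bis(tert-butyldimethylsilyloxy)phenyl]acryloyloxy}labd-8(17)-en-19-oate | C=C1CC[C@H]2[C@](C)(CCC[C@]2(C)C(=O)OCC[Si](C)(C)C)[C@@H]1CC[C@H](C)CCOC(=O)/C=C/c1ccc(O[Si](C)(C)C(C)(C)C)c(O[Si](C)(C)C(C)(C)C)c1 | intermediate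
26 | CNP0130717.2, (5β,9β,13S)-15-[(E)-caffeoyloxy]labd-8(17)-en-19-oic acid | C=C1CC[C@H]2[C@](C)(CCC[C@]2(C)C(=O)O)[C@@H]1CC[C@H](C)CCOC(=O)/C=C/c1ccc(O)c(O)c1 | target

**Summary**

Total step count: 14. Longest linear sequence: 13 steps (steps 1–11, 13 and 14).

Steps most likely to fail:

Step 8 (key step). The acyl radical may lose CO before it meets ethylene, the C6 radical may take up more ethylene instead of cyclising, or hydrogen abstraction may occur at other C–H sites. The fallback uses known chemistry and sets out from 14: addition of CH2=CHMgBr (THF, −78 °C) gives the allylic alcohol F1, Dess–Martin oxidation gives the vinyl ketone F2, and samarium diiodide-mediated reductive cyclisation (SmI2, t-BuOH, THF, −78 °C), in which the enone radical anion attacks the enoate β-carbon, closes C5–C6 and comes back to the route at 16.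

Step 9. Methylation may occur at the ketone-derived enolate if the silyl enol ether is lost, or on the wrong face of the C4 enolate. The fallback sets out from 16 and controls C4 by steric differentiation of two identical esters instead of by facial attack: ketalisation with ethylene glycol gives the dioxolane F3; LDA then 2-(trimethylsilyl)ethyl chloroformate gives the C4 geminal diester F4; i-Bu2AlH at low temperature reduces the less hindered α-ester to the hydroxymethyl ester F5; the thiocarbonylimidazolide F6 is deoxygenated with Bu3SnH (Barton–McCombie) to the methyl ketal F7; aqueous acid removes the ketal, equilibrates C9 and comes back to the route at 19.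

Step 4. Transfer of the hindered alkenyl group may be incomplete, or the aluminate enolate may fail to react with the triflating agent or lose its regiochemistry by proton exchange. The fallback sets out from the aluminium enolate 8: quenching with acetic anhydride gives the isolable enol acetate F8, which is cleaved with MeLi to the regiodefined lithium enolate and triflated with the same pyridyl triflimide, coming back to the route at 10.

Further compounds
F1 | step 8 | 2-(trimethylsilyl)ethyl (3S)-3-[(5S)-7-(tert-butyldiphenylsilyloxy)-3-hydroxy-5... allylic alcohol: 3-[1-(1-hydroxyprop-2-enyl)-4-methyl-6-silyloxyhexyl]-3-methylcyclohex-1-ene-1-carboxylate | C[Si](C)(C)CCOC(=O)C1=C[C@@](C)(C(C(O)C=C)CC[C@H](C)CCO[Si](c2ccccc2)(c2ccccc2)C(C)(C)C)CCC1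
F2 | step 8 | corresponding vinyl ketone (C8 acryloyl group) | C[Si](C)(C)CCOC(=O)C1=C[C@@](C)(C(C(=O)C=C)CC[C@H](C)CCO[Si](c2ccccc2)(c2ccccc2)C(C)(C)C)CCC1
F3 | step 9 | 8,8-ethylenedioxy ketal of 16 | O1CCOC12CC[C@H]3[C@](C)(CCCC3C(=O)OCC[Si](C)(C)C)C2CC[C@H](C)CCO[Si](c2ccccc2)(c2ccccc2)C(C)(C)C
F4 | step 9 | C4 geminal bis[2-(trimethylsilyl)ethyl] diester ketal | O1CCOC12CC[C@H]3[C@](C)(CCCC3(C(=O)OCC[Si](C)(C)C)C(=O)OCC[Si](C)(C)C)C2CC[C@H](C)CCO[Si](c2ccccc2)(c2ccccc2)C(C)(C)C
F5 | step 9 | 4α-hydroxymethyl 4β-ester ketal | O1CCOC12CC[C@H]3[C@](C)(CCC[C@]3(CO)C(=O)OCC[Si](C)(C)C)C2CC[C@H](C)CCO[Si](c2ccccc2)(c2ccccc2)C(C)(C)C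
F6 | step 9 | O-(imidazol-1-ylthiocarbonyl) derivative of F5 | O1CCOC12CC[C@H]3[C@](C)(CCC[C@]3(COC(=S)n4ccnc4)C(=O)OCC[Si](C)(C)C)C2CC[C@H](C)CCO[Si](c2ccccc2)(c2ccccc2)C(C)(C)C
F7 | step 9 | 8,8-ethylenedioxy ketal of 19 | O1CCOC12CC[C@H]3[C@](C)(CCC[C@]3(C)C(=O)OCC[Si](C)(C)C)C2CC[C@H](C)CCO[Si](c2ccccc2)(c2ccccc2)C(C)(C)C
F8 | step 4 | (3S)-3-methyl-3-[(5S)-7-(tert-butyldiphenylsilyloxy)-5-methylhept-1-en-2-yl]cyclohex-1-en-1-yl acetate | CC(=O)OC1=C[C@@](C)(C(=C)CC[C@H](C)CCO[Si](c2ccccc2)(c2ccccc2)C(C)(C)C)CCC1
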